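**Retrosynthetic overview**
- The last bond made is C10'–C11' of the side chain. It is formed by a crossed Kolbe electrolysis: double decarboxylation, then radical–radical union of two CH2 carbons of like polarity. The partners are (5E,7E)-nona-5,7-dienoic acid and the complete dioxine-undecanoic acid.
- Enabling feature: this bond lies inside the unbranched (CH2)13 spacer, ten CH2 from ring carbon C3 and three CH2 from diene carbon C14'. Both radicals are therefore plain primary radicals that cannot reach O1–O2, C4=C5 or the diene (4-pentenyl relationship). The 1,2-dioxine ring (O1–O2, peroxyketal C3) and the methyl ester are inert to oxidation and exchange only degenerately with MeOH.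
- The only ring, the 3,6-dihydro-1,2-dioxine, is closed at O1–C6 by 6-exo-trig peroxy-Michael addition of a C3 hydroperoxyketal to a (2E,4Z)-dienoate, which sets C6. C3 is then set by anomeric equilibration in MeOH/H+.
- The (2E,4Z)-6-oxodienoate comes from dearomatisation of a 2-alkylfuran (singlet oxygen, Me2S, Wittig). The furan is made from furan and 11-bromoundecan-1-ol.
- The dienoic acid comes from sorbyl acetate and a C3 alkoxide-Grignard reagent (Cu catalysis), followed by oxidation.

Key step: step 8

Remark 1: ring locants used throughout are O1, O2, C3 (peroxyketal carbon), C4=C5 and C6 (CH bearing CH2CO2Me). The target is (3R,6R), with OMe and CH2CO2Me cis.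
Remark 2 (assumption): the sense of induction of the catalyst in step 6 cannot be taken from precedent. Both catalyst antipodes are available from D- or L-tert-leucine, and the one that delivers (6R) is meant.

**Step 1**
Reactants: 1 (2E,4E)-hexa-2,4-dien-1-yl acetate (sorbyl acetate); 2 3-chloropropan-1-ol
Product: 4 (5E,7E)-nona-5,7-dien-1-ol, via alkoxide-Grignard reagent 3 (not isolated)
Conditions: 2, MeMgCl, THF, −20 °C; Mg, reflux; then 1, Li2CuCl4 (3 mol %), THF, −20 → 0 °C; aq NH4Cl
Reagents that add atoms: none
Why: Li2CuCl4-catalysed allylic substitution of a dienyl acetate by a Grignard reagent should occur at the primary α-carbon with retention of the (E,E)-diene, the reaction type used for (E,E)-dienol pheromones.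

**Step 2**
Reactants: 4 (5E,7E)-nona-5,7-dien-1-ol
Product: 5 (5E,7E)-nona-5,7-dienoic acid
Conditions: TEMPO (10 mol %), PhI(OAc)2 (2.2 equiv), MeCN–H2O 1:1, 0 °C → rt
Reagents that add atoms: water, O
Why: Oxoammonium-mediated oxidation (TEMPO/PhI(OAc)2) takes the primary alcohol through the aldehyde hydrate to the acid and should neither attack nor isomerise the conjugated diene.

**Step 3**
Reactants: 6 furan; 7 11-bromoundecan-1-ol
Product: 9 11-(furan-2-yl)undecan-1-ol, via 2-furyllithium 8 (not isolated)
Conditions: 6 (2.5 equiv), n-BuLi (2.2 equiv), THF, −78 → 0 °C; then 7, DMPU, 0 °C → rt; H2O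
Reagents that add atoms: none
Why: C2-lithiation of furan and SN2 alkylation with a primary bromide is standard, the first equivalent of 8 serving only to deprotonate the hydroxyl group, so no protecting group is needed.

**Step 4**
Reactants: 9 11-(furan-2-yl)undecan-1-ol; 10 methyl (triphenyl-λ5-phosphanylidene)acetate
Product: 13 methyl (2E,4Z)-17-hydroxy-6-oxoheptadeca-2,4-dienoate, via furan endoperoxide 11 (not isolated), via (Z)-oxoenal 12 (not isolated)
Conditions: O2, tetraphenylporphyrin (cat.), visible light, CH2Cl2, −78 °C; Me2S, −78 → 0 °C; then 10, 0 °C → rt, dark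
Reagents that add atoms: dioxygen (sensitised to singlet oxygen), O=O
Why: [4+2] cycloaddition of singlet oxygen dearomatises the furan, Me2S reduction of the endoperoxide gives the 4-oxo-2-enal whose alkene keeps the ring-derived Z geometry, and the stabilised ylide reacts only with the aldehyde (Wittig reaction) to give the E-enoate.

**Step 5**
Reactants: 13 methyl (2E,4Z)-17-hydroxy-6-oxoheptadeca-2,4-dienoate
Product: 14 methyl (2E,4Z)-6-hydroperoxy-17-hydroxy-6-methoxyheptadeca-2,4-dienoate (racemic)
Conditions: urea·H2O2 (5 equiv), Sc(OTf)3 (10 mol %), MeOH, 0 °C → rt, dark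
Reagents that add atoms: hydrogen peroxide (from urea–hydrogen peroxide), OO; methanol, CO
Why: Lewis-acid-catalysed peroxyketalisation adds MeOH and H2O2 to the ketone through the oxocarbenium ion, the acidic medium excludes Weitz–Scheffer epoxidation, and the racemic new centre does not matter because it is equilibrated in step 6.

**Step 6**
Reactants: 14 methyl (2E,4Z)-6-hydroperoxy-17-hydroxy-6-methoxyheptadeca-2,4-dienoate
Product: 16 methyl [(3R,6R)-3-(11-hydroxyundecyl)-3-methoxy-3,6-dihydro-1,2-dioxin-6-yl]acetate, via C3-epimeric (6R)-dioxines 15 (not isolated)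
Conditions: tert-leucine-derived urea-type bifunctional iminophosphorane (BIMP) catalyst (10 mol %), Et2O, −20 °C; then CSA (30 mol %), MeOH, rt; the minor C3 epimer is separated and resubmitted to CSA/MeOH
Reagents that add atoms: methanol (degenerate exchange at C3), CO
Why: Proposed new method: the iminophosphorane deprotonates the hydroperoxide (far more acidic than the remote alcohol) while the urea N–H groups bind the ester carbonyl (a urea rather than a thiourea, because thioureas reduce peroxides), so that the peroxy anion, held next to the β-carbon by the Z-alkene, adds 6-exo-trig to one face of the E-enoate and sets C6 as R under catalyst control whichever configuration the peroxyketal carbon has; CSA/MeOH then ionises C3 reversibly to the allylic peroxycarbenium ion and funnels both C3 epimers towards the cis (3R,6R) isomer, which has OMe pseudoaxial (anomeric effect) and both carbon substituents pseudoequatorial; the closest known reaction types are the secondary-amine-catalysed racemic peroxy-Michael cyclisation of hydroperoxyketals onto enoates (3-methoxy-1,2-dioxane-6-acetates) and the BIMP-catalysed enantioselective intramolecular oxa-Michael and intermolecular sulfa-Michael additions to unactivated α,β-unsaturated esters.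

**Step 7**
Reactants: 16 methyl [(3R,6R)-3-(11-hydroxyundecyl)-3-methoxy-3,6-dihydro-1,2-dioxin-6-yl]acetate
Product: 17 11-[(3R,6R)-3-methoxy-6-(2-methoxy-2-oxoethyl)-3,6-dihydro-1,2-dioxin-3-yl]undecanoic acid
Conditions: TEMPO (10 mol %), NaClO2 (2 equiv), NaOCl (2 mol %), MeCN–phosphate buffer pH 6.7, rt
Reagents that add atoms: sodium chlorite, [Na+].[O-]Cl=O
Why: TEMPO/hypochlorite oxidation to the aldehyde with in situ Pinnick-type chlorite oxidation runs near neutral pH, so the peroxyketal, the O–O bond (inert to oxidants), the electron-poor ring alkene and both stereocentres should be untouched.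

**Step 8**
Reactants: 17 11-[(3R,6R)-3-methoxy-6-(2-methoxy-2-oxoethyl)-3,6-dihydro-1,2-dioxin-3-yl]undecanoic acid; 5 (5E,7E)-nona-5,7-dienoic acid
Product: 18 xestin A
Conditions: 17 (1 equiv), 5 (6 equiv), NaOMe (5 mol % of total acid), MeOH, undivided cell, smooth Pt anode, small Pt-wire cathode, constant current ca. 200 mA cm−2, 0–10 °C, stopped before the electrolyte turns basic
Reagents that add atoms: none
Why: At a smooth Pt anode run at high current density both carboxylates are oxidised by one electron, lose CO2 and leave two unstabilised primary radicals (octa-4,6-dienyl from 5, 10-(dioxinyl)decyl from 17) that combine in the dense radical layer at the electrode to form the C10'–C11' bond, while protons are discharged to H2 at the cathode. The reaction type is the mixed (crossed) Kolbe electrolysis, the classical anodic decarboxylative coupling by which alkenoic and ω-functionalised alkanoic acids are joined, and it unites two carbons of like polarity without any organometallic or low-valent metal. No ring is closed and no stereocentre is created; C3 and C6 lie ten bonds or more from the radical centre, and any acid-induced ionisation of C3 near the anode is degenerate in MeOH and returns the thermodynamically preferred (3R) epimer. Cross- versus homo-coupling is statistical and is secured by a several-fold excess of the cheap acid 5, whose homodimer is an apolar hydrocarbon that should be easy to remove. The O1–O2 bond and the peroxyketal cannot be oxidised further, and their reduction is avoided because the small-area cathode carries its current by proton discharge from the large excess of acid (quasi-divided cell), while stopping before the medium turns basic suppresses Kornblum–DeLaMare cleavage at C6–H. The diene should be spared because the radical from 5 stands in a 4-pentenyl relationship to it (only slow 4-exo or 5-endo closure), because alkyl-radical addition to a 1,4-disubstituted diene is slow beside radical–radical combination at the electrode, and because the adsorbed carboxylate layer that keeps even MeOH from being oxidised shields the π-system.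

**Compound list**
1 | (2E,4E)-hexa-2,4-dien-1-yl acetate | C/C=C/C=C/COC(C)=O | starting material
2 | 3-chloropropan-1-ol | OCCCCl | starting material
3 | chloromagnesium 3-(chloromagnesio)propan-1-olate | Cl[Mg]OCCC[Mg]Cl | intermediate
4 | (5E,7E)-nona-5,7-dien-1-ol | C/C=C/C=C/CCCCO | intermediate
5 | (5E,7E)-nona-5,7-dienoic acid | C/C=C/C=C/CCCC(=O)O | intermediate
6 | furan | c1ccoc1 | starting material
7 | 11-bromoundecan-1-ol | OCCCCCCCCCCCBr | starting material
8 | 2-furyllithium | [Li]c1ccco1 | intermediate
9 | 11-(furan-2-yl)undecan-1-ol | OCCCCCCCCCCCc1ccco1 | intermediate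
10 | methyl (triphenyl-λ5-phosphanylidene)acetate | COC(=O)C=P(c1ccccc1)(c1ccccc1)c1ccccc1 | starting material
11 | 1-(11-hydroxyundecyl)-2,3,7-trioxabicyclo[2.2.1]hept-5-ene (racemic) | OCCCCCCCCCCCC12C=CC(OO1)O2 | intermediate
12 | (2Z)-15-hydroxy-4-oxopentadec-2-enal | O=C/C=C\C(=O)CCCCCCCCCCCO | intermediate
13 | methyl (2E,4Z)-17-hydroxy-6-oxoheptadeca-2,4-dienoate | COC(=O)/C=C/C=C\C(=O)CCCCCCCCCCCO | intermediate
14 | methyl (2E,4Z)-6-hydroperoxy-17-hydroxy-6-methoxyheptadeca-2,4-dienoate (racemic) | COC(=O)/C=C/C=C\C(OC)(OO)CCCCCCCCCCCO | intermediate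
15 | methyl [(6R)-3-(11-hydroxyundecyl)-3-methoxy-3,6-dihydro-1,2-dioxin-6-yl]acetate, both C3 epimers | OCCCCCCCCCCCC1(OC)C=C[C@@H](CC(=O)OC)OO1 | intermediate
16 | methyl [(3R,6R)-3-(11-hydroxyundecyl)-3-methoxy-3,6-dihydro-1,2-dioxin-6-yl]acetate | OCCCCCCCCCCC[C@]1(OC)C=C[C@@H](CC(=O)OC)OO1 | intermediate
17 | 11-[(3R,6R)-3-methoxy-6-(2-methoxy-2-oxoethyl)-3,6-dihydro-1,2-dioxin-3-yl]undecanoic acid | OC(=O)CCCCCCCCCC[C@]1(OC)C=C[C@@H](CC(=O)OC)OO1 | intermediate
18 | xestin A, methyl [(3R,6R)-3-methoxy-3-[(14E,16E)-octadeca-14,16-dien-1-yl]-3,6-dihydro-1,2-dioxin-6-yl]acetate | C/C=C/C=C/CCCCCCCCCCCCC[C@]1(OC)C=C[C@@H](CC(=O)OC)OO1 | target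

**Step count**
Total step count: 8.
Longest linear sequence: 6 (steps 3–8).

**Steps most likely to fail**

1. **Step 6 (Proposed new method).**
   - What may go wrong:
     - Catalyst control over the enoate face may be incomplete for the mismatched C3 epimer of the racemic hydroperoxyketal.
     - A non-selective background cyclisation may compete.
     - Reversible retro-Michael opening may erode the C6 configuration.
     - Base-induced Kornblum–DeLaMare cleavage may occur.
   - The fallback uses known chemistry, sets out from 14 and returns at 16.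
   - 14 is cyclised with catalytic Et2NH in CF3CH2OH (racemic peroxy-Michael cyclisation) to the racemic methyl [3-(11-hydroxyundecyl)-3-methoxy-3,6-dihydro-1,2-dioxin-6-yl]acetate F1.
   - F1 is resolved through its labile C3 position. Acid-catalysed trans-ketalisation (CSA) is run in neat ethyl (S)-lactate under reduced pressure to strip MeOH. This should give the two thermodynamic cis peroxyketals, the (3R,6R)-lactyl peroxyketal F2 and the (3S,6S)-lactyl peroxyketal F3. They are diastereomers and are separated by chromatography.
   - CSA/MeOH on F2 exchanges the lactate for methoxy, leaves C6 untouched and gives 16.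

2. **Step 8.**
   - What may go wrong:
     - The diene may be oxidised at the anode or may trap radicals.
     - The O–O bond may be cleaved at the cathode.
     - Over-oxidation to cations (Hofer–Moest pathway) may occur.
     - The statistical product distribution may be unfavourable.
   - The fallback sets out from 5 and 8 and returns at 18. It makes the same CH2–CH2 bond before any O–O bond exists.
   - 5 is converted with N-hydroxyphthalimide/DIC into 1,3-dioxoisoindolin-2-yl (5E,7E)-nona-5,7-dienoate F4.
   - 8 is alkylated with excess commercial 1,10-dibromodecane to 2-(10-bromodecyl)furan F5. Zn dust/LiCl then gives [10-(furan-2-yl)decyl]zinc bromide F6.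
   - Nickel-catalysed decarboxylative Negishi-type alkyl–alkyl coupling of F4 with F6 (NiCl2·glyme, 4,4'-di-tert-butyl-2,2'-bipyridine, THF–DMF, rt) gives 2-[(14E,16E)-octadeca-14,16-dien-1-yl]furan F7.
   - The furan takes up singlet oxygen far faster than an acyclic 1,4-dialkyl diene. It is photooxygenated at −78 °C to one equivalent of uptake, giving the full-chain furan endoperoxide F8.
   - F8 is reduced with Me2S to (2Z,18E,20E)-4-oxodocosa-2,18,20-trienal F9. Olefination with 10 gives methyl (2E,4Z,20E,22E)-6-oxotetracosa-2,4,20,22-tetraenoate F10.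
   - The conditions of step 5 give methyl (2E,4Z,20E,22E)-6-hydroperoxy-6-methoxytetracosa-2,4,20,22-tetraenoate F11.
   - The conditions of step 6 lead through the C3-epimeric (6R)-xestins F12 to 18.

3. **Step 5.**
   - What may go wrong:
     - The addition equilibrium may be unfavourable for the conjugated ketone.
     - Acid may induce Z→E isomerisation.
     - Oxa-Michael closure followed by aromatisation to a furan-2-acetate may compete.
   - The fallback sets out from 13 and returns at 14.
   - The ketone is first driven irreversibly to its ketal with HC(OMe)3 and catalytic CSA in MeOH at 0 °C. This gives methyl (2E,4Z)-17-hydroxy-6,6-dimethoxyheptadeca-2,4-dienoate F13.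
   - F13 is then trans-peroxyketalised with anhydrous ethereal H2O2 and catalytic PPTS, exchanging one methoxy group for the better α-effect nucleophile, to give 14.

**Further compounds**
F1 | step 6 | methyl [3-(11-hydroxyundecyl)-3-methoxy-3,6-dihydro-1,2-dioxin-6-yl]acetate, racemic | OCCCCCCCCCCCC1(OC)C=CC(CC(=O)OC)OO1
F2 | step 6 | ethyl (2S)-2-{[(3R,6R)-3-(11-hydroxyundecyl)-6-(2-methoxy-2-oxoethyl)-3,6-dihydro-1,2-dioxin-3-yl]oxy}propanoate | OCCCCCCCCCCC[C@]1(O[C@@H](C)C(=O)OCC)C=C[C@@H](CC(=O)OC)OO1
F3 | step 6 | ethyl (2S)-2-{[(3S,6S)-3-(11-hydroxyundecyl)-6-(2-methoxy-2-oxoethyl)-3,6-dihydro-1,2-dioxin-3-yl]oxy}propanoate | OCCCCCCCCCCC[C@@]1(O[C@@H](C)C(=O)OCC)C=C[C@H](CC(=O)OC)OO1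
F4 | step 8 | 1,3-dioxoisoindolin-2-yl (5E,7E)-nona-5,7-dienoate | C/C=C/C=C/CCCC(=O)ON1C(=O)c2ccccc2C1=O
F5 | step 8 | 2-(10-bromodecyl)furan | BrCCCCCCCCCCc1ccco1
F6 | step 8 | [10-(furan-2-yl)decyl]zinc bromide | Br[Zn]CCCCCCCCCCc1ccco1
F7 | step 8 | 2-[(14E,16E)-octadeca-14,16-dien-1-yl]furan | C/C=C/C=C/CCCCCCCCCCCCCc1ccco1
F8 | step 8 | 1-[(14E,16E)-octadeca-14,16-dien-1-yl]-2,3,7-trioxabicyclo[2.2.1]hept-5-ene (racemic) | C/C=C/C=C/CCCCCCCCCCCCCC12C=CC(OO1)O2
F9 | step 8 | (2Z,18E,20E)-4-oxodocosa-2,18,20-trienal | C/C=C/C=C/CCCCCCCCCCCCCC(=O)/C=C\C=O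
F10 | step 8 | methyl (2E,4Z,20E,22E)-6-oxotetracosa-2,4,20,22-tetraenoate | C/C=C/C=C/CCCCCCCCCCCCCC(=O)/C=C\C=C\C(=O)OC
F11 | step 8 | methyl (2E,4Z,20E,22E)-6-hydroperoxy-6-methoxytetracosa-2,4,20,22-tetraenoate (racemic) | C/C=C/C=C/CCCCCCCCCCCCCC(OC)(OO)/C=C\C=C\C(=O)OC
F12 | step 8 | methyl [(6R)-3-methoxy-3-[(14E,16E)-octadeca-14,16-dien-1-yl]-3,6-dihydro-1,2-dioxin-6-yl]acetate, both C3 epimers | C/C=C/C=C/CCCCCCCCCCCCCC1(OC)C=C[C@@H](CC(=O)OC)OO1
F13 | step 5 | methyl (2E,4Z)-17-hydroxy-6,6-dimethoxyheptadeca-2,4-dienoate | COC(=O)/C=C/C=C\C(OC)(OC)CCCCCCCCCCCO
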